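## Retrosynthetic overview

1. The target comes from a 4,5-cis bis-tiglate cyclohexenone by late C6 hydroxylation (trans to iPr); the isopropyl group comes from an isopropenyl group by chemoselective hydrogenation.
2. The cis C4 tiglate comes from Mitsunobu inversion, with tiglic acid, of a 4,5-trans 4-hydroxy-5-isopropenylcyclohexenone.
3. The only ring formed, the p-menthane carbocycle, is closed by a catalytic asymmetric intramolecular carbonyl-ene (Prins) reaction of an acyclic, fully oxidised (Z)-4-oxo-neral. This is the C1–C6 bond (geranyl numbering) that monoterpene cyclases form (neryl cation → α-terpinyl cation → isopropenyl by proton loss), and it sets C4 and C5.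
4. The (Z)-4-oxo-enal comes from singlet-oxygen opening of a 2-prenyl-3-(tigloyloxymethyl)furan, a rosefuran-type acyclic monoterpene; the furan fixes the Z geometry.
5. The furan comes from 3-furanmethanol, prenyl bromide and tigloyl chloride in one pot. Ring order: the purchased furan is opened, then the cyclohexenone is closed in step 3.

Assumption: the SMILES is taken literally. Both esters are tiglates (Tig = (2E)-2-methylbut-2-enoyl), and the ring is (4S,5R,6R) in cyclohex-2-en-1-one numbering, with C4-OTig cis to C5-iPr and C6-OH trans to both.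

## Route

Step 1
Reactants: 1 furan-3-ylmethanol; 2 1-bromo-3-methylbut-2-ene (prenyl bromide); 3 (2E)-2-methylbut-2-enoyl chloride (tigloyl chloride)
Product: 6 [2-(3-methylbut-2-en-1-yl)furan-3-yl]methyl (2E)-2-methylbut-2-enoate, via dilithiated furan-3-ylmethanol 4 (not isolated), via lithium (2-prenylfuran-3-yl)methanolate 5 (not isolated)
Conditions: n-BuLi (2.1 equiv), THF, −78 to 0 °C; 2 (1.0 equiv), −78 to 0 °C; then 3 (1.1 equiv), −78 to 0 °C; aq. NH4Cl
Reagents that add atoms: prenyl bromide 2, CC(C)=CCBr; tigloyl chloride 3, C/C=C(\C)C(Cl)=O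
Why: the CH2OLi group directs the second lithiation to C2 (directed ortho-metalation at the furan α-position next to it), the carbanion is alkylated by the allylic bromide (SN2) much faster than the alkoxide, and the alkoxide is then O-acylated in the same flask; no stereocentre is formed.

Step 2
Reactants: 6 [2-(3-methylbut-2-en-1-yl)furan-3-yl]methyl (2E)-2-methylbut-2-enoate
Product: 8 (2Z)-7-methyl-4-oxo-3-[(tigloyloxy)methyl]octa-2,6-dienal, via furan endoperoxide 7 (not isolated)
Conditions: O2, tetraphenylporphyrin (0.5 mol %), visible light, CH2Cl2, −78 °C; then Me2S (3 equiv), −78 to 0 °C; used at once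
Reagents that add atoms: dioxygen, O=O
Why: singlet oxygen adds [4+2] to the electron-rich furan far faster than it reacts with the prenyl alkene or the electron-poor tiglate, and Me2S reduction of the endoperoxide releases the cis-ene-dicarbonyl (furan photooxygenation with reductive ring opening), so the Z geometry needed for ring closure comes from the furan; no stereocentre.

Step 3
Reactants: 8 (2Z)-7-methyl-4-oxo-3-[(tigloyloxy)methyl]octa-2,6-dienal
Product: 9 (4R,5S)-4-hydroxy-5-(prop-1-en-2-yl)-2-[(tigloyloxy)methyl]cyclohex-2-en-1-one (4,5-trans)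
Conditions: confined chiral imidodiphosphorimidate Brønsted acid (IDPi; two 3,3′-diaryl-BINOL units, perfluoroaryl groups, N-perfluoroarylsulfonyl core; 3 mol %; the antipode that turns neral into (1R,6S)-trans-isopiperitenol), CH2Cl2, −40 °C
Reagents that add atoms: none
Why: Proposed new method: the chiral acid activates the Z-held aldehyde, the tethered 2-methylprop-1-enyl terminus attacks it through a six-membered half-chair with the forming isopropenyl group and the carbinol oxygen both pseudo-equatorial (4,5-trans), a methyl hydrogen passes to oxygen (intramolecular carbonyl-ene/Prins cyclisation), and the confined chiral anion selects the aldehyde face so that C4 is R and C5 is S; the closest known reaction type is the IDPi-catalysed cyclisation of neral to (1R,6S)-trans-isopiperitenol, which has the same spatial sense, the new element being the 4-oxo group in the tether.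

Step 4
Reactants: 9 (4R,5S)-4-hydroxy-5-(prop-1-en-2-yl)-2-[(tigloyloxy)methyl]cyclohex-2-en-1-one; 10 (2E)-2-methylbut-2-enoic acid (tiglic acid)
Product: 12 (4S,5S)-5-(prop-1-en-2-yl)-4-(tigloyloxy)-2-[(tigloyloxy)methyl]cyclohex-2-en-1-one (4,5-cis), via alkoxyphosphonium tiglate 11 (not isolated)
Conditions: PPh3 (1.5 equiv), DIAD (1.5 equiv), THF, 0 °C (betaine pre-formed); then 10 (1.5 equiv) and 9, 0 °C to rt
Reagents that add atoms: tiglic acid 10, C/C=C(\C)C(=O)O
Why: Mitsunobu esterification: the C4 alcohol is activated as its alkoxyphosphonium ion and displaced by tiglate in an SN2 step with inversion (SN2′ and ionisation are disfavoured because the allyl unit is part of an enone), which turns the 4,5-trans alcohol into the 4,5-cis tiglate (C4 now S) while pre-forming the betaine keeps free PPh3 away from the allylic CH2OTig group.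

Step 5
Reactants: 12 (4S,5S)-5-(prop-1-en-2-yl)-4-(tigloyloxy)-2-[(tigloyloxy)methyl]cyclohex-2-en-1-one
Product: 13 (4R,5S)-5-(propan-2-yl)-4-(tigloyloxy)-2-[(tigloyloxy)methyl]cyclohex-2-en-1-one (4,5-cis)
Conditions: H2 (1 atm), RhCl(PPh3)3 (5 mol %), benzene, rt
Reagents that add atoms: none
Why: homogeneous hydrogenation with RhCl(PPh3)3 reduces the 1,1-disubstituted isopropenyl alkene and leaves the trisubstituted conjugated alkenes (enone and both tiglates) untouched, as in carvone to carvotanacetone; no stereocentre is formed, and the C4 descriptor changes from S to R only because the CIP priorities change.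

Step 6
Reactants: 13 (4R,5S)-5-(propan-2-yl)-4-(tigloyloxy)-2-[(tigloyloxy)methyl]cyclohex-2-en-1-one
Product: 15 (4S,5R,6R)-6-hydroxy-5-(propan-2-yl)-4-(tigloyloxy)-2-[(tigloyloxy)methyl]cyclohex-2-en-1-one (the target), via sodium dienolate 14 (not isolated)
Conditions: NaN(SiMe3)2 (1.1 equiv), THF, −78 °C, 30 min; 3-phenyl-2-(phenylsulfonyl)oxaziridine (1.3 equiv), −78 °C; AcOH quench at −78 °C
Reagents that add atoms: 3-phenyl-2-(phenylsulfonyl)oxaziridine, O=S(=O)(c1ccccc1)N1OC1c1ccccc1
Why: kinetic α′-deprotonation gives the cross-conjugated sodium dienolate, and the oxaziridine oxygen (Davis enolate hydroxylation) is delivered to C6 on the face opposite the adjacent C5 isopropyl group and the pseudo-axial C4 tiglate, giving the 5,6-trans (6R) alcohol; the descriptor changes at C4 and C5 are CIP priority changes only.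

## Compound list

1 | furan-3-ylmethanol (3-furanmethanol) | OCc1ccoc1 | starting material
2 | 1-bromo-3-methylbut-2-ene (prenyl bromide) | CC(C)=CCBr | starting material
3 | (2E)-2-methylbut-2-enoyl chloride (tigloyl chloride) | C/C=C(\C)C(Cl)=O | starting material
4 | lithium (2-lithiofuran-3-yl)methanolate (dianion) | [Li]OCc1ccoc1[Li] | intermediate (not isolated)
5 | lithium [2-(3-methylbut-2-en-1-yl)furan-3-yl]methanolate | [Li]OCc1ccoc1CC=C(C)C | intermediate (not isolated)
6 | [2-(3-methylbut-2-en-1-yl)furan-3-yl]methyl (2E)-2-methylbut-2-enoate | C/C=C(\C)C(=O)OCc1ccoc1CC=C(C)C | intermediate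
7 | [1-(3-methylbut-2-en-1-yl)-2,3,7-trioxabicyclo[2.2.1]hept-5-en-6-yl]methyl (2E)-2-methylbut-2-enoate (racemic endoperoxide) | C/C=C(\C)C(=O)OCC1=CC2OOC1(CC=C(C)C)O2 | intermediate (not isolated)
8 | (2Z)-7-methyl-4-oxo-3-[(tigloyloxy)methyl]octa-2,6-dienal | O=C/C=C(\C(=O)CC=C(C)C)COC(=O)/C(C)=C/C | intermediate
9 | (4R,5S)-4-hydroxy-5-(prop-1-en-2-yl)-2-[(tigloyloxy)methyl]cyclohex-2-en-1-one (4,5-trans) | C/C=C(\C)C(=O)OCC1=C[C@@H](O)[C@H](C(C)=C)CC1=O | intermediate
10 | (2E)-2-methylbut-2-enoic acid (tiglic acid) | C/C=C(\C)C(=O)O | starting material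
11 | C4-O-triphenylphosphonium derivative of 9, tiglate salt | C/C=C(\C)C(=O)OCC1=C[C@@H](O[P+](c2ccccc2)(c2ccccc2)c2ccccc2)[C@H](C(C)=C)CC1=O.C/C=C(\C)C(=O)[O-] | intermediate (not isolated)
12 | (4S,5S)-5-(prop-1-en-2-yl)-4-(tigloyloxy)-2-[(tigloyloxy)methyl]cyclohex-2-en-1-one (4,5-cis) | C/C=C(\C)C(=O)OCC1=C[C@H](OC(=O)/C(C)=C/C)[C@H](C(C)=C)CC1=O | intermediate
13 | (4R,5S)-5-(propan-2-yl)-4-(tigloyloxy)-2-[(tigloyloxy)methyl]cyclohex-2-en-1-one (4,5-cis) | C/C=C(\C)C(=O)OCC1=C[C@H](OC(=O)/C(C)=C/C)[C@H](C(C)C)CC1=O | intermediate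
14 | sodium cross-conjugated dienolate of 13 (C1–O−, C1=C6; C4 and C5 as in 13) | C/C=C(\C)C(=O)OCC1=C[C@H](OC(=O)/C(C)=C/C)[C@H](C(C)C)C=C1[O-].[Na+] | intermediate (not isolated)
15 | (4S,5R,6R)-6-hydroxy-5-(propan-2-yl)-4-(tigloyloxy)-2-[(tigloyloxy)methyl]cyclohex-2-en-1-one (3-hydroxy-5,7-bis(tigloyloxy)carvotacetone) | C/C=C(\C)C(=O)OCC1=C[C@H](OC(=O)/C(C)=C/C)[C@H](C(C)C)[C@@H](O)C1=O | target

## Step count and risks

Total step count: 6. Longest linear sequence: 6 steps, from 1.

The three steps most likely to fail:

Step 3, the ring closure. The enal may isomerise from Z to E, the skipped enone may move into conjugation, or the acid-labile γ-hydroxy enone may dehydrate before a useful ee is reached. The fallback sets out from 8 and comes back at 9. The ring is closed without asymmetric induction by Me2AlCl (1.1 equiv, CH2Cl2, −78 °C; Lewis-acid carbonyl-ene, still 4,5-trans) to give the racemic trans-alcohol F1. This is resolved by lipase-catalysed acylation (Candida antarctica lipase B, vinyl acetate, tert-butyl methyl ether, 30 °C). By the Kazlauskas rule, with the C5 side as the large group, the (4R)-enantiomer is acetylated to the (4R,5S)-acetate F2, and the (4S,5R)-alcohol F3 is left behind and removed by chromatography. Butanolysis of F2 with the same lipase (n-BuOH) releases 9 without touching the tiglate.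

Step 4, the Mitsunobu inversion. Tiglic acid is only weakly acidic, the allylic carbinol is hindered, elimination to a dienone and then a phenol can compete, and free PPh3 can attack the allylic CH2OTig unit. The fallback sets out from 9 and comes back at 12. MsCl and Et3N (CH2Cl2, −20 °C) give the (4R,5S)-mesylate F4. This is displaced with inversion by cesium (2E)-2-methylbut-2-enoate (made from Cs2CO3 and 10) with 18-crown-6 in toluene at 40 °C, a carboxylate SN2 displacement in place of phosphonium activation, to give 12.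

Step 6, the α′-hydroxylation. Deprotonation at C4 instead of C6 would expel the allylic tiglate and lead to aromatisation, and the enolate can add to the sulfonimine by-product. The fallback sets out from 13 and comes back at 15. Soft enolisation with Me3SiOTf and Et3N (CH2Cl2, −78 °C) gives the cross-conjugated trimethylsilyl dienol ether F5. Rubottom oxidation with dimethyldioxirane (acetone, −78 °C; attack anti to iPr and OTig) gives the 6-trimethylsilyloxy ketone F6. Aqueous citric acid in THF removes the silyl group to give 15.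

## Further compounds

F1 | step 3 | racemic 4,5-trans alcohol (9 together with its mirror image) | C/C=C(\C)C(=O)OCC1=C[C@@H](O)[C@H](C(C)=C)CC1=O.C/C=C(\C)C(=O)OCC1=C[C@H](O)[C@@H](C(C)=C)CC1=O
F2 | step 3 | (4R,5S)-4-acetoxy-5-(prop-1-en-2-yl)-2-[(tigloyloxy)methyl]cyclohex-2-en-1-one | C/C=C(\C)C(=O)OCC1=C[C@@H](OC(C)=O)[C@H](C(C)=C)CC1=O
F3 | step 3 | (4S,5R)-4-hydroxy-5-(prop-1-en-2-yl)-2-[(tigloyloxy)methyl]cyclohex-2-en-1-one (mirror image of 9) | C/C=C(\C)C(=O)OCC1=C[C@H](O)[C@@H](C(C)=C)CC1=O
F4 | step 4 | (4R,5S)-4-(methanesulfonyloxy)-5-(prop-1-en-2-yl)-2-[(tigloyloxy)methyl]cyclohex-2-en-1-one | C/C=C(\C)C(=O)OCC1=C[C@@H](OS(C)(=O)=O)[C@H](C(C)=C)CC1=O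
F5 | step 6 | trimethylsilyl dienol ether of 13 (1-trimethylsilyloxycyclohexa-1,5-diene; C4 and C5 as in 13) | C/C=C(\C)C(=O)OCC1=C[C@H](OC(=O)/C(C)=C/C)[C@H](C(C)C)C=C1O[Si](C)(C)C
F6 | step 6 | 6-O-trimethylsilyl ether of 15 | C/C=C(\C)C(=O)OCC1=C[C@H](OC(=O)/C(C)=C/C)[C@H](C(C)C)[C@@H](O[Si](C)(C)C)C1=O
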